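The 14-membered carbocycle is opened at the bond between C4, the methyl-bearing epoxide carbon, and the ring methylene C5 (cembrane numbering). C4 and the carbinol carbon C7 stand in a 1,4-relationship, so the epoxy alcohol is read as a γ,δ-unsaturated ketone. A nickel-catalysed reductive coupling of a but-2-ynyl group (C2–C3≡C4–C18) with a vinyl ketone (C5=C6–C7=O) should close the macrocycle, form C4–C5 and fix the (E)-C3=C4 alkene in one operation. Its precursor is an open-chain dienynone that already carries the cis-disubstituted α-methylene-γ-butyrolactone, the C13 acetate and the C12 methyl group. Reagent-controlled ketone reduction and epoxidation then set C7, C3 and C4.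

Key step: step 12

Numbering used throughout:
- C1 is the lactone carbon bearing the C2 chain, and C2 is a CH2.
- C3 and C4 are the epoxide carbons; C18 is the methyl on C4.
- C5 and C6 are CH2 groups, and C7 is the carbinol carbon.
- C8 carries the exocyclic methylene C19H2, and C9–C11 are CH2 groups.
- C12 carries the methyl C20, C13 carries OAc, and C14 carries the lactone oxygen.
- C15 carries the exocyclic methylene C17H2, and C16 is the lactone C=O.
- The target is (1S,3R,4R,7S,12S,13R,14R), with a cis lactone and an epoxide of the (E)-alkene type.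

Assumption: in step 1 the antipode of the Josiphos ligand is taken that delivers the (S)-ester. Both antipodes are commercial.

Step 1
Reactants: 1 (5-bromopent-1-yn-1-yl)trimethylsilane; 2 methyl (E)-but-2-enoate
Product: 4 methyl (S)-3-methyl-8-(trimethylsilyl)oct-7-ynoate, via Grignard reagent 3 (not isolated)
Conditions: Mg, Et2O, reflux; then 2, CuBr·SMe2 (5 mol %), Josiphos SL-J001 (6 mol %), t-BuOMe, −75 °C; aq NH4Cl
Reagents that add atoms: none
Why: Copper-catalysed asymmetric conjugate addition of a primary alkylmagnesium bromide to an (E)-enoate: the chiral ferrocenyl diphosphine on copper leaves one face of the β-carbon of 2 open and thereby sets C12 as S, while the silyl cap removes the acidic alkyne proton.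

Step 2
Reactants: 4 methyl (S)-3-methyl-8-(trimethylsilyl)oct-7-ynoate
Product: 5 methyl (S)-3-methyloct-7-ynoate
Conditions: K2CO3 (cat.), MeOH, rt
Reagents that add atoms: none
Why: Carbonate-catalysed methanolytic protodesilylation of the alkynylsilane, which cannot change the methyl ester in methanol and leaves C12 untouched.

Step 3
Reactants: 5 methyl (S)-3-methyloct-7-ynoate
Product: 6 methyl (S)-7-iodo-3-methyloct-7-enoate
Conditions: NaI, Me3SiCl, H2O, MeCN, rt
Reagents that add atoms: sodium iodide, [Na+].[I-]
Why: Markovnikov hydroiodination of the terminal alkyne with hydrogen iodide made in the flask should stop at the 2-iodoalk-1-ene, the later handle for C7, and the methyl ester is inert at room temperature.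

Step 4
Reactants: 6 methyl (S)-7-iodo-3-methyloct-7-enoate
Product: 7 (S)-7-iodo-3-methyloct-7-enal
Conditions: i-Bu2AlH, CH2Cl2, −78 °C; aq potassium sodium tartrate
Reagents that add atoms: none
Why: Partial ester reduction: the tetrahedral aluminium hemiacetal is stable at −78 °C and collapses to the aldehyde only on work-up, and neither the alkenyl iodide nor C12 is affected.

Step 5
Reactants: 8 pent-3-yn-1-ol
Product: 9 pent-3-ynal
Conditions: Dess–Martin periodinane, CH2Cl2, 0 °C to rt
Reagents that add atoms: none
Why: Dess–Martin oxidation works without base, which should prevent the drift of the β,γ-alkynyl aldehyde to its allenyl isomer; 9 is used at once as a solution.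

Step 6
Reactants: 9 pent-3-ynal; 10 methyl propiolate
Product: 12 methyl 3-hydroxy-2-methylidenehept-5-ynoate (racemic), via vinylalane 11 (not isolated)
Conditions: 10, i-Bu2AlH, N-methylmorpholine N-oxide, THF, 0 °C; then 9, 0 °C to rt
Reagents that add atoms: none
Why: Vinylalumination, a base-free equivalent of the Morita–Baylis–Hillman reaction: hydroalumination of 10 gives the α-aluminated acrylate 11, which adds 1,2 to 9; the new carbinol centre is racemic and is erased in step 7.

Step 7
Reactants: 12 methyl 3-hydroxy-2-methylidenehept-5-ynoate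
Product: 13 methyl (Z)-2-(bromomethyl)hept-2-en-5-ynoate
Conditions: NBS, Me2S, CH2Cl2, 0 °C to rt
Reagents that add atoms: N-bromosuccinimide, O=C1CCC(=O)N1Br
Why: Corey–Kim-type activation of the allylic alcohol followed by SN2′ attack of bromide moves the double bond into conjugation and should give the (Z)-bromide, in which the C2 chain is cis to CH2Br.

Step 8
Reactants: 7 (S)-7-iodo-3-methyloct-7-enal; 13 methyl (Z)-2-(bromomethyl)hept-2-en-5-ynoate
Product: 16 methyl (3S,4R,5R,6S)-3-(but-2-yn-1-yl)-4-hydroxy-10-iodo-6-methyl-2-methylidene-5-[(phenylamino)oxy]undec-10-enoate, via aminoxy aldehyde 14 (not isolated), via allylindium reagent 15 (not isolated)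
Conditions: PhNO, L-proline (20 mol %), DMSO, rt; then 13, In powder, DMSO–H2O, rt
Reagents that add atoms: nitrosobenzene, O=Nc1ccccc1
Why: Tandem enamine-catalysed α-aminoxylation and Barbier-type indium allylation: L-proline directs the oxygen of nitrosobenzene to one enamine face and sets C13 as R under catalyst control, and 15 should then add through a chair transition state to the aldehyde held in a five-membered chelate of trivalent indium with the carbonyl and C13 oxygens, which sets C14 as R (syn to C13–O) and C1 as S (syn adduct, precursor of the cis-lactone).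

Step 9
Reactants: 16 methyl (3S,4R,5R,6S)-3-(but-2-yn-1-yl)-4-hydroxy-10-iodo-6-methyl-2-methylidene-5-[(phenylamino)oxy]undec-10-enoate
Product: 18 (4S,5R)-4-(but-2-yn-1-yl)-5-[(1R,2S)-1-hydroxy-6-iodo-2-methylhept-6-en-1-yl]-3-methylideneoxolan-2-one, via diol ester 17 (not isolated)
Conditions: Zn dust, AcOH–THF, rt
Reagents that add atoms: none
Why: Reductive N–O cleavage by zinc, then acid-catalysed lactonisation of the γ-hydroxy ester 17, in which the C14 hydroxyl closes the five-membered ring faster than the C13 hydroxyl could close a six-membered one; no stereocentre is touched and the syn C1/C14 pair becomes the cis-4,5-disubstituted lactone.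

Step 10
Reactants: 18 (4S,5R)-4-(but-2-yn-1-yl)-5-[(1R,2S)-1-hydroxy-6-iodo-2-methylhept-6-en-1-yl]-3-methylideneoxolan-2-one
Product: 19 (1R,2S)-1-[(2R,3S)-3-(but-2-yn-1-yl)-4-methylidene-5-oxooxolan-2-yl]-6-iodo-2-methylhept-6-en-1-yl acetate
Conditions: Ac2O, pyridine, DMAP (cat.), CH2Cl2, 0 °C
Reagents that add atoms: acetic anhydride, CC(=O)OC(C)=O
Why: DMAP-catalysed acetylation of the only free hydroxyl group, with retention at C13.

Step 11
Reactants: 19 (1R,2S)-1-[(2R,3S)-3-(but-2-yn-1-yl)-4-methylidene-5-oxooxolan-2-yl]-6-iodo-2-methylhept-6-en-1-yl acetate; 20 tributyl(vinyl)stannane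
Product: 21 (1R,2S)-1-[(2R,3S)-3-(but-2-yn-1-yl)-4-methylidene-5-oxooxolan-2-yl]-2-methyl-6-methylidene-7-oxonon-8-en-1-yl acetate
Conditions: CO (3 atm), PdCl2(MeCN)2 (5 mol %), BHT, DMF, rt to 40 °C
Reagents that add atoms: carbon monoxide, [C-]#[O+]
Why: Carbonylative Stille coupling, the standard entry to unsymmetrical divinyl ketones: oxidative addition of the alkenyl iodide, CO insertion, vinyl transfer from tin and reductive elimination build C5–C7 in one step under neutral conditions that spare the alkyne, the acetate and the α-methylene lactone.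

Step 12
Reactants: 21 (1R,2S)-1-[(2R,3S)-3-(but-2-yn-1-yl)-4-methylidene-5-oxooxolan-2-yl]-2-methyl-6-methylidene-7-oxonon-8-en-1-yl acetate
Product: 22 (1S,3E,12S,13R,14R)-13-acetoxy-7-oxocembra-3,8(19),15(17)-trien-16,14-olide
Conditions: Ni(cod)2 (20 mol %), PBu3 (40 mol %), Et3B, MeOH–THF, 50 °C, 21 added by syringe pump (final 2 mM)
Reagents that add atoms: none
Why: Proposed new method: zerovalent nickel should bind the unsubstituted vinyl ketone (C5=C6–C7=O) and the C3≡C4 alkyne of 21 and couple them oxidatively to an oxygen-bound divalent nickel enolate metallacycle in which C5 is bonded to C4, after which methanol protonates the enolate at C6, Et3B passes an ethyl group to nickel, β-hydride elimination expels ethene and C–H reductive elimination at C3 releases 22 and zerovalent nickel. The closest known reaction types are the nickel-catalysed reductive coupling of enones with alkynes (intermolecular and in five- and six-membered ring closures) and the nickel-catalysed reductive macrocyclisation of ynals; the macrocyclic enone version is what has not been shown. The only ring closed is the 14-membered carbocycle, in an endo mode in which both alkyne carbons and both vinyl carbons become ring members. No stereocentre is created, and the (E)-geometry of C3=C4 follows from the syn addition of C5 and hydrogen across the alkyne. The step needs bond formation at C4 and not at C3, which the small phosphine should secure by placing the methyl group at the bond-forming carbon and the β-branched C2 chain next to nickel, and it needs the vinyl group to react in preference to C8=C19 and C15=C17, which their α-substituents secure (weak binding to nickel; coupling at C17 would demand a bridged metallacycle with a bridgehead alkene, coupling at C19 a more strained 12-membered ring). Slow addition at high dilution should hold back oligomerisation.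

Step 13
Reactants: 22 (1S,3E,12S,13R,14R)-13-acetoxy-7-oxocembra-3,8(19),15(17)-trien-16,14-olide
Product: 23 (1S,3E,7S,12S,13R,14R)-13-acetoxy-7-hydroxycembra-3,8(19),15(17)-trien-16,14-olide
Conditions: (R)-2-methyl-CBS-oxazaborolidine, catecholborane, toluene, −78 °C
Reagents that add atoms: none
Why: Corey–Bakshi–Shibata reduction: the (R)-oxazaborolidine binds the ketone with the branched alkenyl carbon C8 as the large and C6H2 as the small substituent and delivers hydride to the face that gives the (7S)-alcohol, and catecholborane at low temperature reduces 1,2 without hydroborating the alkenes.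

Step 14
Reactants: 23 (1S,3E,7S,12S,13R,14R)-13-acetoxy-7-hydroxycembra-3,8(19),15(17)-trien-16,14-olide
Product: 24 (1S,3R,4R,7S,12S,13R,14R)-13-acetoxy-3,4-epoxy-7-hydroxycembra-8(19),15(17)-dien-16,14-olide (CNP0230083.1)
Conditions: D-fructose-derived Shi ketone (30 mol %), KHSO5 (as 2KHSO5·KHSO4·K2SO4), K2CO3, Bu4NHSO4 (cat.), MeCN–dimethoxymethane/aq Na2B4O7 buffer, 0 °C
Reagents that add atoms: potassium peroxymonosulfate, [K+].[O-]S(=O)(=O)OO
Why: Shi epoxidation: the chiral dioxirane reacts fastest with the only electron-rich trisubstituted (E)-alkene and, through the spiro transition state, the D-fructose-derived ketone should give the (3R,4R)-epoxide, while the 1,1-disubstituted C8=C19 and the electron-poor C15=C17 alkenes react much more slowly.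

Compound list
1 | (5-bromopent-1-yn-1-yl)trimethylsilane | C[Si](C)(C)C#CCCCBr | starting material
2 | methyl (E)-but-2-enoate | C/C=C/C(=O)OC | starting material
3 | [5-(trimethylsilyl)pent-4-yn-1-yl]magnesium bromide | C[Si](C)(C)C#CCCC[Mg]Br | intermediate
4 | methyl (S)-3-methyl-8-(trimethylsilyl)oct-7-ynoate | C[Si](C)(C)C#CCCC[C@H](C)CC(=O)OC | intermediate
5 | methyl (S)-3-methyloct-7-ynoate | C#CCCC[C@H](C)CC(=O)OC | intermediate
6 | methyl (S)-7-iodo-3-methyloct-7-enoate | C=C(I)CCC[C@H](C)CC(=O)OC | intermediate
7 | (S)-7-iodo-3-methyloct-7-enal | C=C(I)CCC[C@H](C)CC=O | intermediate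
8 | pent-3-yn-1-ol | CC#CCCO | starting material
9 | pent-3-ynal | CC#CCC=O | intermediate
10 | methyl propiolate | C#CC(=O)OC | starting material
11 | [1-(methoxycarbonyl)ethenyl]diisobutylaluminium | C=C(C(=O)OC)[Al](CC(C)C)CC(C)C | intermediate
12 | methyl 3-hydroxy-2-methylidenehept-5-ynoate (racemic) | C=C(C(O)CC#CC)C(=O)OC | intermediate
13 | methyl (Z)-2-(bromomethyl)hept-2-en-5-ynoate | BrC/C(C(=O)OC)=C\CC#CC | intermediate
14 | (2R,3S)-7-iodo-3-methyl-2-[(phenylamino)oxy]oct-7-enal | C=C(I)CCC[C@H](C)[C@@H](ONc1ccccc1)C=O | intermediate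
15 | allylindium reagent from 13, written as the dibromide | Br[In](Br)C/C(C(=O)OC)=C\CC#CC | intermediate
16 | methyl (3S,4R,5R,6S)-3-(but-2-yn-1-yl)-4-hydroxy-10-iodo-6-methyl-2-methylidene-5-[(phenylamino)oxy]undec-10-enoate | C=C(I)CCC[C@H](C)[C@@H](ONc1ccccc1)[C@H](O)[C@@H](CC#CC)C(=C)C(=O)OC | intermediate
17 | methyl (3S,4R,5R,6S)-3-(but-2-yn-1-yl)-4,5-dihydroxy-10-iodo-6-methyl-2-methylideneundec-10-enoate | C=C(I)CCC[C@H](C)[C@@H](O)[C@H](O)[C@@H](CC#CC)C(=C)C(=O)OC | intermediate
18 | (4S,5R)-4-(but-2-yn-1-yl)-5-[(1R,2S)-1-hydroxy-6-iodo-2-methylhept-6-en-1-yl]-3-methylideneoxolan-2-one | C=C(I)CCC[C@H](C)[C@@H](O)[C@@H]1OC(=O)C(=C)[C@@H]1CC#CC | intermediate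
19 | (1R,2S)-1-[(2R,3S)-3-(but-2-yn-1-yl)-4-methylidene-5-oxooxolan-2-yl]-6-iodo-2-methylhept-6-en-1-yl acetate | C=C(I)CCC[C@H](C)[C@@H](OC(C)=O)[C@@H]1OC(=O)C(=C)[C@@H]1CC#CC | intermediate
20 | tributyl(vinyl)stannane | C=C[Sn](CCCC)(CCCC)CCCC | starting material
21 | (1R,2S)-1-[(2R,3S)-3-(but-2-yn-1-yl)-4-methylidene-5-oxooxolan-2-yl]-2-methyl-6-methylidene-7-oxonon-8-en-1-yl acetate | C=CC(=O)C(=C)CCC[C@H](C)[C@@H](OC(C)=O)[C@@H]1OC(=O)C(=C)[C@@H]1CC#CC | intermediate
22 | (1S,3E,12S,13R,14R)-13-acetoxy-7-oxocembra-3,8(19),15(17)-trien-16,14-olide | C=C1CCC[C@H](C)[C@@H](OC(C)=O)[C@@H]2OC(=O)C(=C)[C@@H]2C/C=C(\C)CCC1=O | intermediate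
23 | (1S,3E,7S,12S,13R,14R)-13-acetoxy-7-hydroxycembra-3,8(19),15(17)-trien-16,14-olide | C=C1CCC[C@H](C)[C@@H](OC(C)=O)[C@@H]2OC(=O)C(=C)[C@@H]2C/C=C(\C)CC[C@@H]1O | intermediate
24 | (1S,3R,4R,7S,12S,13R,14R)-13-acetoxy-3,4-epoxy-7-hydroxycembra-8(19),15(17)-dien-16,14-olide | C=C1CCC[C@H](C)[C@@H](OC(C)=O)[C@@H]2OC(=O)C(=C)[C@@H]2C[C@H]2O[C@]2(C)CC[C@@H]1O | target

Total step count: 14. Longest linear sequence: 11 steps (steps 1–4 and 8–14). Steps 5–7 build the side branch.

Steps most likely to fail

1. Step 12 (ring closure).
   - Risks: oligomerisation may outrun the slow 14-membered closure, the coupling may start at the wrong alkyne carbon, and free phosphine may trigger polymerisation of the vinyl ketone.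
   - The fallback uses known chemistry, closes the same C4–C5 bond, and sets out from 19.
   - Nozaki–Hiyama–Kishi coupling with acrolein (CrCl2, cat. NiCl2, DMF) should give the divinyl carbinol F1 as both C7 epimers. This is harmless because C7 becomes a ketone.
   - Palladium-catalysed syn-hydrostannation (Bu3SnH, PdCl2(PPh3)2, THF) should put tin on the less hindered, methyl-bearing alkyne carbon and give the (E)-alkenylstannane F2.
   - Iododestannylation (I2, CH2Cl2, 0 °C) gives the (E)-alkenyl iodide F3.
   - An intramolecular Heck reaction at high dilution (Pd(OAc)2, Bu4NCl, NaHCO3, DMF) adds the alkenylpalladium species to the CH2 terminus of the vinyl carbinol. β-Hydride elimination towards the carbinol C–H gives the enol, and its tautomer is 22, where the route is rejoined.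

2. Step 8 (aminoxylation and allylation).
   - Risks: chelation by the anilinooxy group may be too weak in DMSO, so facial selectivity at C14 may be poor. The aminoxy aldehyde may also decompose before it is trapped.
   - The fallback sets out from 7. The same proline-catalysed aminoxylation is quenched with NaBH4 to give the aminoxy alcohol F4.
   - Zn/AcOH cleaves the N–O bond to the diol F5.
   - TEMPO/PhI(OAc)2 oxidises only the primary alcohol and gives the free α-hydroxy aldehyde F6.
   - An indium Barbier reaction of F6 with 13 in water, where a free α-hydroxyl binds trivalent indium strongly, should give the syn,syn diol ester 17. Lactonisation to 18 rejoins the route.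

3. Step 14 (epoxidation).
   - Risks: the face preferred by the catalyst may be the one the macrocycle hides, epoxidation of the C8=C19 allylic alcohol alkene may compete, and the basic medium may damage the acetate or the lactone.
   - The fallback sets out from 22, in which both exocyclic methylene groups are conjugated to carbonyl groups, so C3=C4 is the only nucleophilic alkene.
   - Buffered mCPBA (NaHCO3, CH2Cl2, 0 °C) should attack the outer face of the macrocycle under substrate control and give the epoxy ketone F7.
   - The reduction of step 13 applied to F7 then gives 24 directly.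

Further compounds
F1 | step 12 | (1R,2S)-1-[(2R,3S)-3-(but-2-yn-1-yl)-4-methylidene-5-oxooxolan-2-yl]-7-hydroxy-2-methyl-6-methylidenenon-8-en-1-yl acetate (both C7 epimers) | C=CC(O)C(=C)CCC[C@H](C)[C@@H](OC(C)=O)[C@@H]1OC(=O)C(=C)[C@@H]1CC#CC
F2 | step 12 | (1R,2S)-7-hydroxy-2-methyl-6-methylidene-1-{(2R,3S)-4-methylidene-5-oxo-3-[(2E)-3-(tributylstannyl)but-2-en-1-yl]oxolan-2-yl}non-8-en-1-yl acetate | C=CC(O)C(=C)CCC[C@H](C)[C@@H](OC(C)=O)[C@@H]1OC(=O)C(=C)[C@@H]1C/C=C(\C)[Sn](CCCC)(CCCC)CCCC
F3 | step 12 | (1R,2S)-7-hydroxy-1-{(2R,3S)-3-[(2E)-3-iodobut-2-en-1-yl]-4-methylidene-5-oxooxolan-2-yl}-2-methyl-6-methylidenenon-8-en-1-yl acetate | C=CC(O)C(=C)CCC[C@H](C)[C@@H](OC(C)=O)[C@@H]1OC(=O)C(=C)[C@@H]1C/C=C(\C)I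
F4 | step 8 | (2R,3S)-7-iodo-3-methyl-2-[(phenylamino)oxy]oct-7-en-1-ol | C=C(I)CCC[C@H](C)[C@@H](ONc1ccccc1)CO
F5 | step 8 | (2R,3S)-7-iodo-3-methyloct-7-ene-1,2-diol | C=C(I)CCC[C@H](C)[C@@H](O)CO
F6 | step 8 | (2R,3S)-2-hydroxy-7-iodo-3-methyloct-7-enal | C=C(I)CCC[C@H](C)[C@@H](O)C=O
F7 | step 14 | (1S,3R,4R,12S,13R,14R)-13-acetoxy-3,4-epoxy-7-oxocembra-8(19),15(17)-dien-16,14-olide | C=C1CCC[C@H](C)[C@@H](OC(C)=O)[C@@H]2OC(=O)C(=C)[C@@H]2C[C@H]2O[C@]2(C)CCC1=O
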